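(The data are simulated for substances that don't exist, noise included.)

Ask for the end first.

| flask | substrate | enzyme | remark | time |
|---|---|---|---|---|
| alder | 0.098 M | 33 µM | run made earlier |  |
| maple | 0.098 M | 120 µM | run made earlier |  |
| larch | 0.070 M | 56 µM | run made earlier |  |
| north-east | 0.20 M | 120 µM |  | 20 h |
| east | 0.025 M | 80 µM |  | 20 h |
| south-west | 0.40 M | 150 µM |  | 20 h |
| south-east | 0.098 M | 56 µM |  | 20 h |

| run | time / h | target / % | substrate / % |
|---|---|---|---|
| alder | 3.00 | 38 | 64 |
| alder | 6.00 | 54 | 46 |
| alder | 8.00 | 58 | 40 |
| alder | 12.0 | 67 | 33 |
| alder | 15.0 | 73 | 28 |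
| alder | 20.0 | 77 | 25 |
| maple | 1.50 | 51 | 52 |
| maple | 2.50 | 61 | 38 |
| maple | 4.00 | 69 | 29 |
| maple | 6.00 | 78 | 23 |
| maple | 8.00 | 83 | 19 |
| maple | 12.0 | 85 | 14 |
| maple | 20.0 | 90 | 11 |
| larch | 2.00 | 32 | 69 |
| larch | 5.00 | 49 | 48 |
| larch | 10.0 | 66 | 37 |
| larch | 15.0 | 74 | 28 |
| larch | 20.0 | 77 | 23 |

(standard deviation of a reading: 1.5 percentage points)

* the flasks by amount of target, in percent of the substrate charged, highest first, at 20 h (north-east / east / south-west / south-east)
* the amount of target, in percent of the substrate charged of the flask you put first, at 20 h
* the amount of target, in percent of the substrate charged of the flask you put last, at 20 h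

In the maple run the last reading gave target 90% and substrate 11%, which sum to 101%, so I took the charge itself as the ceiling, 100%, and asked how fast it is approached.

Let f be the substrate left as a fraction of its charge. I anchored every reckoning on that maple reading and scaled it with c_enzyme × time and, where the charge differed, with charged c_substrate raised to the order less one. Order 2 in substrate then left 31.0% in the alder run, and order 3 left 20.6%, against a reading of 25%. They were off by 6 percentage points and 4.4 points in opposite directions, with a scatter of 1.5 points, so they made my bracket. For east, order 2 gave 57.9% of target as my estimated upper bound and order 3 gave 53.1% as my estimated lower one. For south-west the two closed up, at 97.6% and 97.6%.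

To tighten this I took order 2.5. The dose of a flask is f to the power −1.5, less one, and it grows in proportion to c_enzyme × time × (charged c_substrate)^1.5; maple's last reading puts it at 26.4. Scaled to the larch run, this left 24.1%, against a reading of 23%. The doses were 272 for south-west, 77.0 for north-east, 12.3 for south-east and 2.27 for east. That gave south-west 97.6% of target and east 54.6%.

The forecast, reasoning “so the order is about 2.5 in substrate”, said south-west > north-east > south-east > east, with 97% and 55%; its low lies inside my bracket.

The flasks gave south-west > north-east > south-east > east, with 97.6% and 56.5%, and east also lay inside the bracket.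

    substrate → decomposition product (k = 1.20 × 10⁻⁷ s⁻¹)
    substrate + enzyme → target + enzyme, rate k2*[substrate]^2.5*[enzyme]/(1 + ([substrate]/Kh2)^2.5) (0.140 M, k = 74.0 M⁻²·⁵ s⁻¹)

East had not come to rest at 20 h, holding 43% substrate. Ten times the dose of east gave 87.9% of target, and east at 200 h stood at 87.2%. A neighbour of east charged with 0.015 M had a dose giving 38.1%, and at 20 h that neighbour stood at 40.1%. The saturation that the forecast said could lower the high end made no difference in south-west. Ten times the time would still lift south-west, from 97.6% to 99.4%.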